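**Strategy.** The cyclopentane is closed last, between its CH2 (C3) and the isopropyl-bearing carbinol carbon (C4). The 2-acetoxy/4-hydroxy pair of that ring is a masked β-hydroxy ketone. An intramolecular aldol of a C1 acetyl group onto a C5 isobutyryl ketone, both held trans on a preformed cycloheptenone, should therefore form the C3–C4 bond, the trans-fused hydroazulene and the C4 stereocentre in one operation. The new tertiary hydroxyl then directs the reduction at C2. The triketone precursor arises from an (S)-4-silyloxycyclohepta-2,6-dienone (Still–Gennari olefination, RCM) by anti-selective conjugate addition and aldol trapping. The three esters are introduced one at a time as each hydroxyl is unveiled.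

Key step: step 10

Remark: atoms carry daucane numbers throughout, precursors included (C1 methyl-bearing ring-fusion carbon, C2 acetoxy carbon, C3 ring CH2, C4 isopropyl carbinol carbon, C5 ring-fusion CH, C6 aroyloxy carbon, C7 CH2, C8=C9 the methyl-substituted alkene, C10 benzoyloxy carbon; β is the face of the C1 methyl); 2-bromo-3-methylbut-1-ene and 4-[(tert-butyldimethylsilyl)oxy]benzoic acid are assumed to be catalogue compounds.

Step 1
Reactants: 1 methyl (S)-oxirane-2-carboxylate (methyl (S)-glycidate); 2 isopropenylmagnesium bromide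
Product: 3 methyl (S)-2-hydroxy-4-methylpent-4-enoate
Conditions: CuI (10 mol %), THF, −40 °C; aq. NH4Cl
Reagents that add atoms: isopropenylmagnesium bromide, CC(=C)[Mg]Br
Why: The alkenyl cuprate formed in situ should open the glycidic ester by SN2 attack at the unsubstituted C3 faster than the Grignard reagent adds to the ester at −40 °C (copper-catalysed epoxide opening), so the (S) stereocentre, the later C6, is carried over unchanged.

Step 2
Reactants: 3 methyl (S)-2-hydroxy-4-methylpent-4-enoate; 4 tert-butyldimethylsilyl chloride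
Product: 5 methyl (S)-2-[(tert-butyldimethylsilyl)oxy]-4-methylpent-4-enoate
Conditions: imidazole, DMF, 0 °C to rt
Reagents that add atoms: tert-butyldimethylsilyl chloride, CC(C)(C)[Si](C)(C)Cl
Why: Standard silyl ether formation protects the future C6 hydroxyl with a group that should tolerate every step up to step 15 and later steers the conjugate addition.

Step 3
Reactants: 5 methyl (S)-2-[(tert-butyldimethylsilyl)oxy]-4-methylpent-4-enoate
Product: 6 (S)-2-[(tert-butyldimethylsilyl)oxy]-4-methylpent-4-enal
Conditions: DIBAL-H (1.1 equiv), CH2Cl2, −78 °C; Rochelle salt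
Reagents that add atoms: none
Why: DIBAL-H partial reduction of the α-silyloxy ester stops at the tetrahedral aluminium hemiacetal at −78 °C and should give the aldehyde without epimerisation.

Step 4
Reactants: 6 (S)-2-[(tert-butyldimethylsilyl)oxy]-4-methylpent-4-enal; 7 ethyl 2-[bis(2,2,2-trifluoroethoxy)phosphoryl]propanoate
Product: 8 ethyl (2Z,4S)-4-[(tert-butyldimethylsilyl)oxy]-2,6-dimethylhepta-2,6-dienoate
Conditions: KHMDS, 18-crown-6, THF, −78 °C
Reagents that add atoms: ethyl 2-[bis(2,2,2-trifluoroethoxy)phosphoryl]propanoate, CCOC(=O)C(C)P(=O)(OCC(F)(F)F)OCC(F)(F)F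
Why: The Still–Gennari modification of the Horner–Wadsworth–Emmons reaction with an α-methyl bis(trifluoroethyl)phosphonate should give the (Z)-trisubstituted enoate, the geometry that later lets C10 and C6 sit in one ring.

Step 5
Reactants: 8 ethyl (2Z,4S)-4-[(tert-butyldimethylsilyl)oxy]-2,6-dimethylhepta-2,6-dienoate; 9 N,O-dimethylhydroxylamine hydrochloride; 10 vinylmagnesium bromide
Product: 12 (4Z,6S)-6-[(tert-butyldimethylsilyl)oxy]-4,8-dimethylnona-1,4,8-trien-3-one, via Weinreb amide 11 (not isolated)
Conditions: MeNHOMe·HCl, i-PrMgCl, THF, −20 °C; then CH2=CHMgBr, 0 °C; inverse quench into cold aq. KHSO4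
Reagents that add atoms: vinylmagnesium bromide, C=C[Mg]Br
Why: Magnesium-amide aminolysis of the ester gives the Weinreb amide, whose chelated tetrahedral adduct with vinylmagnesium bromide collapses only on cold acidic quench (Weinreb ketone synthesis), so the divinyl ketone should form without over-addition or loss of the Z geometry.

Step 6
Reactants: 12 (4Z,6S)-6-[(tert-butyldimethylsilyl)oxy]-4,8-dimethylnona-1,4,8-trien-3-one
Product: 13 (S)-4-[(tert-butyldimethylsilyl)oxy]-2,6-dimethylcyclohepta-2,6-dien-1-one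
Conditions: Grubbs II (5 mol %), CH2Cl2 (5 mM), 40 °C
Reagents that add atoms: none
Why: Ring-closing metathesis between the vinyl ketone and the 1,1-disubstituted alkene, preorganised by the (Z)-enone, should close the seven-membered ring as the C8=C9 trisubstituted enone with loss of ethene.

Step 7
Reactants: 13 (S)-4-[(tert-butyldimethylsilyl)oxy]-2,6-dimethylcyclohepta-2,6-dien-1-one; 14 2-bromo-3-methylbut-1-ene; 15 acetaldehyde
Product: 18 (5S,6S,7R)-5-[(tert-butyldimethylsilyl)oxy]-7-(1-hydroxyethyl)-3,7-dimethyl-6-(3-methylbut-1-en-2-yl)cyclohept-2-en-1-one (both carbinol epimers), via alkenyl Grignard reagent 16 (not isolated), via bromomagnesium enolate 17 (not isolated)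
Conditions: 14, Mg, THF, rt; then CuBr·SMe2 (20 mol %), 13, THF, −78 to −40 °C; then MeCHO (5 equiv), −78 °C; aq. NH4Cl
Reagents that add atoms: 2-bromo-3-methylbut-1-ene (as its Grignard reagent), C=C(Br)C(C)C; acetaldehyde, CC=O
Why: The copper-catalysed 1,4-addition should go to the less substituted β-carbon C5 of the cross-conjugated dienone anti to the C6 silyloxy group, and the resulting enolate should add acetaldehyde at C1 anti to the new C5 substituent (tandem conjugate addition–aldol trapping), which sets C5 and the quaternary C1 relative to C6 while the carbinol carbon, formed as an epimer mixture, is erased in step 8.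

Step 8
Reactants: 18 (5S,6S,7R)-5-[(tert-butyldimethylsilyl)oxy]-7-(1-hydroxyethyl)-3,7-dimethyl-6-(3-methylbut-1-en-2-yl)cyclohept-2-en-1-one
Product: 19 (5S,6S,7R)-7-acetyl-5-[(tert-butyldimethylsilyl)oxy]-3,7-dimethyl-6-(3-methylbut-1-en-2-yl)cyclohept-2-en-1-one
Conditions: Dess–Martin periodinane, NaHCO3, CH2Cl2, 0 °C to rt
Reagents that add atoms: none
Why: Dess–Martin oxidation converts the secondary carbinol into the acetyl group under buffered, non-basic conditions, and the 2-acyl-2-methyl β-diketone cannot enolise between its carbonyls because C1 is quaternary.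

Step 9
Reactants: 19 (5S,6S,7R)-7-acetyl-5-[(tert-butyldimethylsilyl)oxy]-3,7-dimethyl-6-(3-methylbut-1-en-2-yl)cyclohept-2-en-1-one; 20 ozone
Product: 22 (5S,6S,7R)-7-acetyl-5-[(tert-butyldimethylsilyl)oxy]-3,7-dimethyl-6-(2-methylpropanoyl)cyclohept-2-en-1-one, via secondary ozonide 21 (not isolated)
Conditions: O3, CH2Cl2, −78 °C (Sudan III end point); then Me2S, −78 °C to rt
Reagents that add atoms: ozone, [O-][O+]=O
Why: Ozonolysis with reductive work-up should cleave the isolated 1,1-disubstituted alkene much faster than the electron-poor enone C8=C9 and so unveils the isobutyryl ketone (C4) with loss of formaldehyde.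

Step 10
Reactants: 22 (5S,6S,7R)-7-acetyl-5-[(tert-butyldimethylsilyl)oxy]-3,7-dimethyl-6-(2-methylpropanoyl)cyclohept-2-en-1-one
Product: 24 6α-[(tert-butyldimethylsilyl)oxy]-4β-hydroxydauc-8-ene-2,10-dione (trans-fused; isopropyl α), via lithium enolate 23 (not isolated)
Conditions: LiHMDS (1.1 equiv), THF, −78 °C, then −78 to −20 °C; AcOH quench at −78 °C
Reagents that add atoms: none
Why: LiHMDS should remove a proton from the acetyl CH3 (C3), the only α-position of the C2 ketone because C1 is quaternary and kinetically favoured over the two methine α-hydrogens of the C4 ketone and the γ-hydrogens of the enone, and the lithium enolate then adds through C3 to the C4 carbonyl (intramolecular aldol addition). The closest known reaction type is the base-mediated cyclisation of a 1,4-diketone to a 3-hydroxycyclopentanone. The cyclopentane closes in the 5-(enolendo)-exo-trig mode, the usual though stereoelectronically strained mode of 1,4-diketone aldolisation, which is why the enolate is allowed to warm to −20 °C; C10 (four-membered ring) and the enone β-carbon C8 (bridged ring) are not competitive acceptors. The trans ring fusion is dictated by the trans acetyl/isobutyryl pair fixed in step 7, and at the new stereocentre C4 the isopropyl group should take the α face, where it eclipses H-5 instead of C6 and avoids the β C1 methyl, so the hydroxyl is β. Because the aldolate can revert, a minor C4 epimer should be funnelled to this more stable isomer. The step needs regioselective enolisation without β-elimination of the C6 silyloxy group (through C5–H or vinylogously through C7–H), which the non-nucleophilic amide base at low temperature and the poor silanolate leaving group should secure, and the cold acidic quench prevents dehydration of the ketol.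

Step 11
Reactants: 24 6α-[(tert-butyldimethylsilyl)oxy]-4β-hydroxydauc-8-ene-2,10-dione
Product: 25 6α-[(tert-butyldimethylsilyl)oxy]-2α,4β-dihydroxydauc-8-en-10-one
Conditions: Me4NBH(OAc)3, MeCN/AcOH (1:1), −20 °C
Reagents that add atoms: none
Why: Ligand exchange of the β-oriented C4 hydroxyl on boron followed by intramolecular hydride delivery to the β face of the C2 ketone (Evans–Saksena hydroxyl-directed reduction) should give the 2α-alcohol, i.e. the trans-1,3-diol, while the undirected C10 enone is left untouched.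

Step 12
Reactants: 25 6α-[(tert-butyldimethylsilyl)oxy]-2α,4β-dihydroxydauc-8-en-10-one; 26 acetic anhydride
Product: 27 2α-acetoxy-6α-[(tert-butyldimethylsilyl)oxy]-4β-hydroxydauc-8-en-10-one
Conditions: Ac2O, pyridine, DMAP (cat.), CH2Cl2, 0 °C to rt
Reagents that add atoms: acetic anhydride, CC(=O)OC(C)=O
Why: DMAP-catalysed acetylation should take place at the only secondary hydroxyl (C2) because the tertiary C4 hydroxyl is inert under these conditions.

Step 13
Reactants: 27 2α-acetoxy-6α-[(tert-butyldimethylsilyl)oxy]-4β-hydroxydauc-8-en-10-one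
Product: 28 2α-acetoxy-6α-[(tert-butyldimethylsilyl)oxy]dauc-8-ene-4β,10β-diol
Conditions: NaBH4, CeCl3·7H2O, MeOH, −78 to −40 °C
Reagents that add atoms: none
Why: Luche 1,2-reduction of the enone should deliver hydride anti to the axial C1 methyl group (α face), giving the 10β-allylic alcohol without touching the acetate.

Step 14
Reactants: 28 2α-acetoxy-6α-[(tert-butyldimethylsilyl)oxy]dauc-8-ene-4β,10β-diol; 29 benzoyl chloride
Product: 30 2α-acetoxy-10β-benzoyloxy-6α-[(tert-butyldimethylsilyl)oxy]dauc-8-en-4β-ol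
Conditions: BzCl, pyridine, DMAP, CH2Cl2, rt
Reagents that add atoms: benzoyl chloride, O=C(Cl)c1ccccc1
Why: Benzoylation with nucleophilic catalysis by DMAP should occur at the only secondary hydroxyl (C10), the tertiary C4 hydroxyl again remaining free.

Step 15
Reactants: 30 2α-acetoxy-10β-benzoyloxy-6α-[(tert-butyldimethylsilyl)oxy]dauc-8-en-4β-ol
Product: 31 2α-acetoxy-10β-benzoyloxydauc-8-ene-4β,6α-diol
Conditions: HF·pyridine, pyridine/THF, 0 °C to rt
Reagents that add atoms: none
Why: HF·pyridine cleaves the secondary alkyl TBS ether under mildly acidic conditions that should leave the acetate, the allylic benzoate and the tertiary alcohol untouched.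

Step 16
Reactants: 31 2α-acetoxy-10β-benzoyloxydauc-8-ene-4β,6α-diol; 32 4-[(tert-butyldimethylsilyl)oxy]benzoic acid
Product: 33 2α-acetoxy-10β-benzoyloxy-6α-{4-[(tert-butyldimethylsilyl)oxy]benzoyloxy}dauc-8-en-4β-ol
Conditions: EDC·HCl, DMAP, CH2Cl2, rt
Reagents that add atoms: 4-[(tert-butyldimethylsilyl)oxy]benzoic acid, CC(C)(C)[Si](C)(C)Oc1ccc(cc1)C(O)=O
Why: Steglich esterification should acylate the only secondary hydroxyl (C6) with retention of configuration, the phenol of the acid being masked as its silyl ether.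

Step 17
Reactants: 33 2α-acetoxy-10β-benzoyloxy-6α-{4-[(tert-butyldimethylsilyl)oxy]benzoyloxy}dauc-8-en-4β-ol
Product: 34 2α-acetoxy-10β-benzoyloxy-6α-(4-hydroxybenzoyloxy)dauc-8-en-4β-ol (CNP0316187.1)
Conditions: TBAF, AcOH, THF, 0 °C
Reagents that add atoms: none
Why: Buffered fluoride should cleave the aryl silyl ether selectively, the acetic acid buffer suppressing ester cleavage and acyl migration, to give the target.

**Compound list**

1 | methyl (S)-oxirane-2-carboxylate | COC(=O)[C@@H]1CO1 | starting material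
2 | isopropenylmagnesium bromide | CC(=C)[Mg]Br | starting material
3 | methyl (S)-2-hydroxy-4-methylpent-4-enoate | C=C(C)C[C@H](O)C(=O)OC | intermediate
4 | tert-butyldimethylsilyl chloride | CC(C)(C)[Si](C)(C)Cl | starting material
5 | methyl (S)-2-[(tert-butyldimethylsilyl)oxy]-4-methylpent-4-enoate | C=C(C)C[C@H](O[Si](C)(C)C(C)(C)C)C(=O)OC | intermediate
6 | (S)-2-[(tert-butyldimethylsilyl)oxy]-4-methylpent-4-enal | C=C(C)C[C@H](O[Si](C)(C)C(C)(C)C)C=O | intermediate
7 | ethyl 2-[bis(2,2,2-trifluoroethoxy)phosphoryl]propanoate | CCOC(=O)C(C)P(=O)(OCC(F)(F)F)OCC(F)(F)F | starting material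
8 | ethyl (2Z,4S)-4-[(tert-butyldimethylsilyl)oxy]-2,6-dimethylhepta-2,6-dienoate | CCOC(=O)/C(C)=C\[C@@H](O[Si](C)(C)C(C)(C)C)CC(C)=C | intermediate
9 | N,O-dimethylhydroxylamine hydrochloride | CNOC.Cl | starting material
10 | vinylmagnesium bromide | C=C[Mg]Br | starting material
11 | (2Z,4S)-4-[(tert-butyldimethylsilyl)oxy]-N-methoxy-N,2,6-trimethylhepta-2,6-dienamide (Weinreb amide) | CON(C)C(=O)/C(C)=C\[C@@H](O[Si](C)(C)C(C)(C)C)CC(C)=C | intermediate (not isolated)
12 | (4Z,6S)-6-[(tert-butyldimethylsilyl)oxy]-4,8-dimethylnona-1,4,8-trien-3-one | C=CC(=O)/C(C)=C\[C@@H](O[Si](C)(C)C(C)(C)C)CC(C)=C | intermediate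
13 | (S)-4-[(tert-butyldimethylsilyl)oxy]-2,6-dimethylcyclohepta-2,6-dien-1-one | O=C1C=C(C)C[C@H](O[Si](C)(C)C(C)(C)C)C=C1C | intermediate
14 | 2-bromo-3-methylbut-1-ene | C=C(Br)C(C)C | starting material
15 | acetaldehyde | CC=O | starting material
16 | (3-methylbut-1-en-2-yl)magnesium bromide | C=C([Mg]Br)C(C)C | intermediate (not isolated)
17 | bromomagnesium enolate of the C5-alkenylated cycloheptenone (C10–O–MgBr, C1=C10) | CC1=C(O[Mg]Br)C=C(C)C[C@H](O[Si](C)(C)C(C)(C)C)[C@H]1C(=C)C(C)C | intermediate (not isolated)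
18 | (5S,6S,7R)-5-[(tert-butyldimethylsilyl)oxy]-7-(1-hydroxyethyl)-3,7-dimethyl-6-(3-methylbut-1-en-2-yl)cyclohept-2-en-1-one (carbinol epimers) | CC(O)[C@]1(C)C(=O)C=C(C)C[C@H](O[Si](C)(C)C(C)(C)C)[C@H]1C(=C)C(C)C | intermediate
19 | (5S,6S,7R)-7-acetyl-5-[(tert-butyldimethylsilyl)oxy]-3,7-dimethyl-6-(3-methylbut-1-en-2-yl)cyclohept-2-en-1-one | CC(=O)[C@]1(C)C(=O)C=C(C)C[C@H](O[Si](C)(C)C(C)(C)C)[C@H]1C(=C)C(C)C | intermediate
20 | ozone | [O-][O+]=O | starting material
21 | secondary ozonide (3-isopropyl-1,2,4-trioxolan-3-yl at C5; mixture at the trioxolane carbon) | CC(=O)[C@]1(C)C(=O)C=C(C)C[C@H](O[Si](C)(C)C(C)(C)C)[C@H]1C2(C(C)C)OOCO2 | intermediate (not isolated)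
22 | (5S,6S,7R)-7-acetyl-5-[(tert-butyldimethylsilyl)oxy]-3,7-dimethyl-6-(2-methylpropanoyl)cyclohept-2-en-1-one | CC(=O)[C@]1(C)C(=O)C=C(C)C[C@H](O[Si](C)(C)C(C)(C)C)[C@H]1C(=O)C(C)C | intermediate
23 | lithium enolate of the acetyl group of 22 | C=C(O[Li])[C@]1(C)C(=O)C=C(C)C[C@H](O[Si](C)(C)C(C)(C)C)[C@H]1C(=O)C(C)C | intermediate (not isolated)
24 | 6α-[(tert-butyldimethylsilyl)oxy]-4β-hydroxydauc-8-ene-2,10-dione (trans-fused, C1 methyl β, H-5 α, isopropyl α) | O=C1C[C@@](O)(C(C)C)[C@@H]2[C@@H](O[Si](C)(C)C(C)(C)C)CC(C)=CC(=O)[C@@]12C | intermediate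
25 | 6α-[(tert-butyldimethylsilyl)oxy]-2α,4β-dihydroxydauc-8-en-10-one | O[C@H]1C[C@@](O)(C(C)C)[C@@H]2[C@@H](O[Si](C)(C)C(C)(C)C)CC(C)=CC(=O)[C@@]12C | intermediate
26 | acetic anhydride | CC(=O)OC(C)=O | starting material
27 | 2α-acetoxy-6α-[(tert-butyldimethylsilyl)oxy]-4β-hydroxydauc-8-en-10-one | CC(=O)O[C@H]1C[C@@](O)(C(C)C)[C@@H]2[C@@H](O[Si](C)(C)C(C)(C)C)CC(C)=CC(=O)[C@@]12C | intermediate
28 | 2α-acetoxy-6α-[(tert-butyldimethylsilyl)oxy]dauc-8-ene-4β,10β-diol | CC(=O)O[C@H]1C[C@@](O)(C(C)C)[C@@H]2[C@@H](O[Si](C)(C)C(C)(C)C)CC(C)=C[C@H](O)[C@@]12C | intermediate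
29 | benzoyl chloride | O=C(Cl)c1ccccc1 | starting material
30 | 2α-acetoxy-10β-benzoyloxy-6α-[(tert-butyldimethylsilyl)oxy]dauc-8-en-4β-ol | CC(=O)O[C@H]1C[C@@](O)(C(C)C)[C@@H]2[C@@H](O[Si](C)(C)C(C)(C)C)CC(C)=C[C@H](OC(=O)c3ccccc3)[C@@]12C | intermediate
31 | 2α-acetoxy-10β-benzoyloxydauc-8-ene-4β,6α-diol | CC(=O)O[C@H]1C[C@@](O)(C(C)C)[C@@H]2[C@@H](O)CC(C)=C[C@H](OC(=O)c3ccccc3)[C@@]12C | intermediate
32 | 4-[(tert-butyldimethylsilyl)oxy]benzoic acid | CC(C)(C)[Si](C)(C)Oc1ccc(cc1)C(O)=O | starting material
33 | 2α-acetoxy-10β-benzoyloxy-6α-{4-[(tert-butyldimethylsilyl)oxy]benzoyloxy}dauc-8-en-4β-ol | CC(=O)O[C@H]1C[C@@](O)(C(C)C)[C@@H]2[C@@H](OC(=O)c3ccc(O[Si](C)(C)C(C)(C)C)cc3)CC(C)=C[C@H](OC(=O)c3ccccc3)[C@@]12C | intermediate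
34 | 2α-acetoxy-10β-benzoyloxy-6α-(4-hydroxybenzoyloxy)dauc-8-en-4β-ol, (1R,2S,4R,5S,6S,10S) | CC(=O)O[C@H]1C[C@@](O)(C(C)C)[C@@H]2[C@@H](OC(=O)c3ccc(O)cc3)CC(C)=C[C@H](OC(=O)c3ccccc3)[C@@]12C | target

**Step count.** Total: 17 steps. Longest linear sequence: 17 steps (the route is fully linear from 1 to 34).

**Steps most likely to fail**

Step 10 (key aldol). What may go wrong: enolisation at C5–H or vinylogously at C7–H with loss of the C6 silanol, or a 5-(enolendo) closure too slow to outrun proton transfer and dehydration of the ketol. The fallback generates the enolate regiospecifically and without base, by an intramolecular samarium Reformatsky reaction. It sets out from 19, in which the acetyl CH3 is the only α-position. LiHMDS with TMSCl as internal quench (THF, −78 °C) should give the trimethylsilyl enol ether F1. NBS (THF, −78 °C) should then give the bromomethyl ketone F2. Ozonolysis (O3, CH2Cl2, −78 °C; Me2S) passes through the ozonide F3 to the bromo triketone F4. SmI2 (2.2 equiv, THF, −78 °C) reduces the C–Br bond to the samarium(III) enolate F5, which should add to the C4 ketone and return to the route at 24.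

Step 7 (conjugate addition–aldol trapping). What may go wrong: reversal of the hindered magnesium aldolate at the quaternary carbon, proton transfer from acetaldehyde to the enolate, or base-induced loss of the silanol towards a tropone. The fallback separates the two bond formations and makes the second one irreversible. It sets out from 13: the copper-catalysed addition of 16 is run in the presence of TMSCl, and the C5-alkenylated trimethylsilyl enol ether F6 is isolated. A TiCl4-mediated Mukaiyama aldol addition of F6 to acetaldehyde 15 (CH2Cl2, −78 °C) should then form the C1–C2 bond anti to the C5 substituent and rejoin the route at 18.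

Step 11 (directed reduction). What may go wrong: slow ligand exchange at the hindered tertiary C4 hydroxyl, so that external hydride attack with poor facial selectivity at C2 takes over. The fallback is a temporary silicon tether. It sets out from 24: chlorodimethylsilane and imidazole (DMF, 0 °C) should give the dimethylsilyl ether F7 of the C4 hydroxyl. SnCl4 (cat., CH2Cl2, −78 °C) then triggers intramolecular hydrosilylation of the C2 ketone from the β face (Davis-type hydride delivery). Work-up with dilute HCl in THF removes the silicon and returns to the route at 25.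

Further compounds

F1 | step 10 | trimethylsilyl enol ether of the acetyl group of 19 | C=C(O[Si](C)(C)C)[C@]1(C)C(=O)C=C(C)C[C@H](O[Si](C)(C)C(C)(C)C)[C@H]1C(=C)C(C)C
F2 | step 10 | (5S,6S,7S)-7-(bromoacetyl)-5-[(tert-butyldimethylsilyl)oxy]-3,7-dimethyl-6-(3-methylbut-1-en-2-yl)cyclohept-2-en-1-one | BrCC(=O)[C@]1(C)C(=O)C=C(C)C[C@H](O[Si](C)(C)C(C)(C)C)[C@H]1C(=C)C(C)C
F3 | step 10 | secondary ozonide of F2 (3-isopropyl-1,2,4-trioxolan-3-yl at C5) | BrCC(=O)[C@]1(C)C(=O)C=C(C)C[C@H](O[Si](C)(C)C(C)(C)C)[C@H]1C2(C(C)C)OOCO2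
F4 | step 10 | (5S,6S,7S)-7-(bromoacetyl)-5-[(tert-butyldimethylsilyl)oxy]-3,7-dimethyl-6-(2-methylpropanoyl)cyclohept-2-en-1-one | BrCC(=O)[C@]1(C)C(=O)C=C(C)C[C@H](O[Si](C)(C)C(C)(C)C)[C@H]1C(=O)C(C)C
F5 | step 10 | diiodosamarium(III) enolate of the acetyl group of 22 | C=C(O[Sm](I)I)[C@]1(C)C(=O)C=C(C)C[C@H](O[Si](C)(C)C(C)(C)C)[C@H]1C(=O)C(C)C
F6 | step 7 | trimethylsilyl enol ether of the C5-alkenylated cycloheptenone (C10–O–SiMe3, C1=C10) | CC1=C(O[Si](C)(C)C)C=C(C)C[C@H](O[Si](C)(C)C(C)(C)C)[C@H]1C(=C)C(C)C
F7 | step 11 | 4β-(dimethylsilyloxy)-6α-[(tert-butyldimethylsilyl)oxy]dauc-8-ene-2,10-dione | O=C1C[C@@](O[SiH](C)C)(C(C)C)[C@@H]2[C@@H](O[Si](C)(C)C(C)(C)C)CC(C)=CC(=O)[C@@]12C
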